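**Strategy.** The dihydrofuran ring of the target is cut into three pieces. O1, C7a and C3a are the hydroxyl and the one free ortho carbon of 4-bromoguaiacol. C3 with its one-carbon branch is the aldehyde carbon of ethyl glyoxylate. C2 with the veratryl group is the carbanion carbon of a chiral benzylic sulfonium ylide. One flask operation joins them: ortho-hydroxyalkylation, conversion of the adduct into an ortho-quinone methide, and [4+1] annulation, which forms C3–C3a, C2–C3 and O1–C2 and sets both stereocentres trans. The precursors are the bromophenol, the glyoxylate and a twofold-symmetric thiolanium salt; bromine at C5 holds the place of the propenal chain.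

Key step: step 4

Assumption: the (2R,5R) sulfide is expected to give the 2R series, by analogy with the sense of its benzylidene transfer to aldehydes; if the sense proves opposite, the mirror-image sulfide, made in the same two steps from (2R,5R)-hexane-2,5-diol, is used instead.

**Step 1**
Reactants: 1 (2S,5S)-hexane-2,5-diol
Product: 2 (2S,5S)-hexane-2,5-diyl dimethanesulfonate
Conditions: MsCl, Et3N, CH2Cl2, 0 °C
Reagents that add atoms: methanesulfonyl chloride, CS(=O)(=O)Cl
Why: O-sulfonylation (mesylation) of both secondary alcohols leaves the C–O bonds intact, so the two S centres pass unchanged into a bis-electrophile.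

**Step 2**
Reactants: 2 (2S,5S)-hexane-2,5-diyl dimethanesulfonate
Product: 3 (2R,5R)-2,5-dimethylthiolane
Conditions: Na2S·9H2O, DMSO, rt; pentane extraction, distillation
Reagents that add atoms: sodium sulfide, [Na+].[Na+].[S-2]
Why: Double SN2 displacement by sulfide, the second a 5-exo-tet ring closure, inverts each carbinol carbon once, so the (2S,5S) dimesylate should give the (2R,5R) thiolane.

**Step 3**
Reactants: 3 (2R,5R)-2,5-dimethylthiolane, 4 3,4-dimethoxybenzyl bromide
Product: 5 (2R,5R)-1-(3,4-dimethoxybenzyl)-2,5-dimethylthiolan-1-ium tetrafluoroborate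
Conditions: AgBF4, CH2Cl2, −20 °C to rt, dark; filtration, precipitation with Et2O
Reagents that add atoms: silver tetrafluoroborate, [Ag+].F[B-](F)(F)F
Why: S-alkylation of the thioether by the benzylic bromide, driven by silver halide abstraction and made irreversible by the non-nucleophilic counter-ion, should give a single salt because the twofold axis of the sulfide makes its two lone pairs equivalent, and no stereocentre is touched.

**Step 4**
Reactants: 6 4-bromo-2-methoxyphenol, 7 ethyl glyoxylate, 5 (2R,5R)-1-(3,4-dimethoxybenzyl)-2,5-dimethylthiolan-1-ium tetrafluoroborate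
Product: 13 ethyl (2R,3R)-5-bromo-2-(3,4-dimethoxyphenyl)-7-methoxy-2,3-dihydro-1-benzofuran-3-carboxylate (trans), via hydroxy ester 8 (not isolated), via benzylic carbonate 9 (not isolated), via ortho-quinone methide 10 (not isolated), via sulfonium ylide 11 (not isolated), via betaine 12 (not isolated)
Conditions: EtMgBr (1.0 equiv), toluene, 0 °C; 7 (1.0 equiv, freshly distilled monomer), −20 °C to rt; Boc2O (1.0 equiv), −78 to −40 °C, re-cool to −78 °C; ylide 11 [from 5 (1.4 equiv), LiN(SiMe3)2 (1.3 equiv), THF, −78 °C] by cannula, −78 to −20 °C; aq NH4Cl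
Reagents that add atoms: none
Why: Proposed new method: the bromomagnesium phenoxide of 6 should deliver the glyoxylate aldehyde to C6, its only free ortho carbon (para is blocked by bromine), and the chelated adduct 8 is O-acylated by Boc2O so that the phenoxide can expel tert-butyl carbonate from the benzylic carbon in an E1cB-type 1,4-elimination to give quinone methide 10, which carries no hydrogen next to the methide carbon and so cannot tautomerise to a styrene. Ylide 11, introduced only when no free aldehyde is left for it to epoxidise, should attack the exocyclic carbon of 10 in a 1,4-sense (C2–C3 bond, arene restored) to give betaine 12, whose phenoxide displaces the thiolane at the benzylic carbon with inversion in a 5-exo-tet closure (O1–C2 bond), which is the mode by which the one new ring forms. The closest known reactions are the magnesium- or titanium-phenoxide ortho-hydroxyalkylation of phenols with glyoxylates, the carbonate-transfer generation of ortho-quinone methides from magnesium phenoxides, and the [4+1] annulation of ortho-quinone methides formed in situ with sulfonium ylides; new is their merger in one flask with an ester-bearing quinone methide and a chiral benzylide. C2 is controlled by the sulfide, since the ylide should react through the conformer that turns the aryl group away from the ring and on the face not shielded by the neighbouring methyl group, which together with the inversion on closure should give 2R. C3 is set relative to C2 in the addition, where the anti approach that keeps the veratryl ring away from the dienone ring leads to the trans ring, and any cis isomer can be brought to trans by enolisation at C3 alone (NaOEt, EtOH), which leaves C2 untouched. The step needs ortho-regioselectivity, 1,4-chemoselectivity, trans-selectivity and enantioselectivity, which the blocked para position and metal chelation, the aromatisation-driven conjugate addition with staged addition of the ylide, and the twofold-symmetric sulfide (one sulfonium salt, one reactive ylide conformer) are meant to secure.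

**Step 5**
Reactants: 13 ethyl (2R,3R)-5-bromo-2-(3,4-dimethoxyphenyl)-7-methoxy-2,3-dihydro-1-benzofuran-3-carboxylate
Product: 14 [(2R,3S)-5-bromo-2-(3,4-dimethoxyphenyl)-7-methoxy-2,3-dihydro-1-benzofuran-3-yl]methanol
Conditions: iBu2AlH (3 equiv), CH2Cl2, −78 to 0 °C; aq KNaC4H4O6 (potassium sodium tartrate)
Reagents that add atoms: none
Why: Ester-to-primary-alcohol reduction by a non-basic aluminium hydride at low temperature should spare the aryl bromide and the benzylic ether and, since no enolate forms at C3, carry the trans relationship through (the C3 descriptor changes from R to S only because the CIP priorities change).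

**Step 6**
Reactants: 14 [(2R,3S)-5-bromo-2-(3,4-dimethoxyphenyl)-7-methoxy-2,3-dihydro-1-benzofuran-3-yl]methanol, 15 3,3-diethoxyprop-1-ene (acrolein diethyl acetal)
Product: 17 4-O-methylbalanophonin: (2E)-3-[(2R,3S)-2-(3,4-dimethoxyphenyl)-3-(hydroxymethyl)-7-methoxy-2,3-dihydro-1-benzofuran-5-yl]prop-2-enal, via diethyl acetal 16 (not isolated)
Conditions: Pd(OAc)2 (3 mol %), nBu4NOAc, K2CO3, KCl, 15 (3 equiv), DMF, 90 °C; then 2 M HCl, rt, short contact
Reagents that add atoms: water, O
Why: A phosphine-free Heck reaction of the aryl bromide at the terminal alkene carbon, with β-hydride elimination toward the benzylic position under acetate and chloride conditions, should give the E cinnamyl acetal, which dilute acid unmasks to the E enal (acetal hydrolysis) without disturbing C2 or C3, neither of which is now next to a carbonyl group.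

**Compound list**

1 | (2S,5S)-hexane-2,5-diol | C[C@H](O)CC[C@H](C)O | starting material
2 | (2S,5S)-hexane-2,5-diyl dimethanesulfonate | C[C@H](OS(C)(=O)=O)CC[C@H](C)OS(C)(=O)=O | intermediate
3 | (2R,5R)-2,5-dimethylthiolane | C[C@@H]1CC[C@@H](C)S1 | intermediate
4 | 3,4-dimethoxybenzyl bromide (veratryl bromide) | COc1ccc(CBr)cc1OC | starting material
5 | (2R,5R)-1-(3,4-dimethoxybenzyl)-2,5-dimethylthiolan-1-ium tetrafluoroborate | C[C@@H]1CC[C@@H](C)[S+]1Cc1ccc(OC)c(OC)c1.F[B-](F)(F)F | intermediate
6 | 4-bromo-2-methoxyphenol | COc1cc(Br)ccc1O | starting material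
7 | ethyl glyoxylate | CCOC(=O)C=O | starting material
8 | ethyl 2-(5-bromo-2-hydroxy-3-methoxyphenyl)-2-hydroxyacetate (racemic; present as its magnesium chelate) | CCOC(=O)C(O)c1cc(Br)cc(OC)c1O | intermediate
9 | ethyl 2-(5-bromo-2-hydroxy-3-methoxyphenyl)-2-[(tert-butoxycarbonyl)oxy]acetate (racemic; present as its magnesium phenoxide) | CCOC(=O)C(OC(=O)OC(C)(C)C)c1cc(Br)cc(OC)c1O | intermediate
10 | ethyl 2-(3-bromo-5-methoxy-6-oxocyclohexa-2,4-dien-1-ylidene)acetate (ortho-quinone methide) | CCOC(=O)C=C1C=C(Br)C=C(OC)C1=O | intermediate
11 | (2R,5R)-2,5-dimethylthiolan-1-ium-1-yl (3,4-dimethoxyphenyl)methanide (sulfonium ylide) | C[C@@H]1CC[C@@H](C)[S+]1[CH-]c1ccc(OC)c(OC)c1 | intermediate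
12 | ethyl (2S,3S)-2-(5-bromo-3-methoxy-2-oxidophenyl)-3-(3,4-dimethoxyphenyl)-3-[(2R,5R)-2,5-dimethylthiolan-1-ium-1-yl]propanoate (anti betaine) | COc1ccc([C@@H]([S+]2[C@H](C)CC[C@H]2C)[C@H](C(=O)OCC)c2cc(Br)cc(OC)c2[O-])cc1OC | intermediate
13 | ethyl (2R,3R)-5-bromo-2-(3,4-dimethoxyphenyl)-7-methoxy-2,3-dihydro-1-benzofuran-3-carboxylate (trans) | COc1ccc([C@@H]2Oc3c(OC)cc(Br)cc3[C@H]2C(=O)OCC)cc1OC | intermediate
14 | [(2R,3S)-5-bromo-2-(3,4-dimethoxyphenyl)-7-methoxy-2,3-dihydro-1-benzofuran-3-yl]methanol (trans) | COc1ccc([C@@H]2Oc3c(OC)cc(Br)cc3[C@H]2CO)cc1OC | intermediate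
15 | 3,3-diethoxyprop-1-ene (acrolein diethyl acetal) | C=CC(OCC)OCC | starting material
16 | {(2R,3S)-5-[(1E)-3,3-diethoxyprop-1-en-1-yl]-2-(3,4-dimethoxyphenyl)-7-methoxy-2,3-dihydro-1-benzofuran-3-yl}methanol | COc1ccc([C@@H]2Oc3c(OC)cc(/C=C/C(OCC)OCC)cc3[C@H]2CO)cc1OC | intermediate
17 | 4-O-methylbalanophonin, (2E)-3-[(2R,3S)-2-(3,4-dimethoxyphenyl)-3-(hydroxymethyl)-7-methoxy-2,3-dihydro-1-benzofuran-5-yl]prop-2-enal | COc1ccc([C@@H]2Oc3c(OC)cc(/C=C/C=O)cc3[C@H]2CO)cc1OC | target

**Step count**

Total steps: 6. Longest linear sequence: 6 steps (1 → 2 → 3 → 5 → 13 → 14 → 17).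

**Steps most likely to fail**

Step 4. The three stages may not stay in sequence:
- the quinone methide may form before the ylide is present and then dimerise or be captured by alkoxide;
- the ylide may be protonated, or acylated by the carbonate;
- the electron-rich benzylic carbon–sulfur bond of the betaine may ionise, so that closure loses its stereospecificity;
- facial selectivity of the ylide may be poor.

Fallback (known chemistry; sets out from 6 and 7, comes back at 13): the bond formations are uncoupled, and C2–C3 is made by dirhodium-carbenoid C–H insertion, an established route to cis-2-aryl-2,3-dihydrobenzofuran-3-carboxylates. Phenol 6 and glyoxylate 7 are joined through the bromomagnesium phenoxide alone (EtMgBr, toluene) and hydroxy ester 8 is isolated. Its phenol is alkylated with bromide 4 (K2CO3, acetone) to give ethyl 2-{5-bromo-2-[(3,4-dimethoxyphenyl)methoxy]-3-methoxyphenyl}-2-hydroxyacetate F1. Dess–Martin oxidation gives ethyl 2-{5-bromo-2-[(3,4-dimethoxyphenyl)methoxy]-3-methoxyphenyl}-2-oxoacetate F2. Condensation with tosylhydrazide gives the N-tosylhydrazone of that keto ester F3, from which DBU expels sulfinate to leave ethyl 2-{5-bromo-2-[(3,4-dimethoxyphenyl)methoxy]-3-methoxyphenyl}-2-diazoacetate F4. Rh2(S-PTTL)4 (dirhodium tetrakis[N-phthaloyl-(S)-tert-leucinate]; its mirror image if the sense requires) closes the ring by insertion into the benzylic ether C–H bond. This should give ethyl (2R,3S)-5-bromo-2-(3,4-dimethoxyphenyl)-7-methoxy-2,3-dihydro-1-benzofuran-3-carboxylate (cis) F5, with C2 fixed by the catalyst. NaOEt in EtOH then epimerises C3 to the trans ester 13.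

Step 6. Oxidative addition into the electron-rich C5–Br bond may be slow. β-Hydride elimination may turn toward the acetal carbon and give the saturated ester. The hydroxymethyl group may reduce the aryl–palladium species. The acid used for unmasking may open the benzylic ether at C2.

Fallback (sets out from 14, comes back at 16): Suzuki–Miyaura coupling of 14 with commercial (E)-2-(3,3-diethoxyprop-1-en-1-yl)-4,4,5,5-tetramethyl-1,3,2-dioxaborolane (Pd(dppf)Cl2, [1,1'-bis(diphenylphosphino)ferrocene]palladium dichloride; K3PO4, dioxane–water, 80 °C). The three-carbon chain arrives with its E geometry and oxidation level already fixed, so no β-hydride elimination has to be steered. Acetal 16 is then hydrolysed to 17 as in the route, or with pyridinium p-toluenesulfonate in wet acetone if C2 is acid-sensitive. No new compound arises (F0).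

Step 3. Silver-promoted ionisation of the electron-rich benzylic bromide may outrun capture by the hindered sulfide, leading to Friedel–Crafts self-alkylation. The bromide also degrades on storage.

Fallback (sets out from 3, comes back at 5): dehydrative S-alkylation of 3 with 3,4-dimethoxybenzyl alcohol (COc1ccc(CO)cc1OC) and HBF4·OEt2 in Et2O at 0 °C, an established route to benzylic sulfonium tetrafluoroborates. The cation is released slowly from a stable alcohol in the presence of excess sulfide and the salt precipitates, so neither silver nor the labile bromide is needed. No new compound arises (F0).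

**Further compounds**

F1 | step 4 | ethyl 2-{5-bromo-2-[(3,4-dimethoxyphenyl)methoxy]-3-methoxyphenyl}-2-hydroxyacetate (racemic) | CCOC(=O)C(O)c1cc(Br)cc(OC)c1OCc1ccc(OC)c(OC)c1
F2 | step 4 | ethyl 2-{5-bromo-2-[(3,4-dimethoxyphenyl)methoxy]-3-methoxyphenyl}-2-oxoacetate | CCOC(=O)C(=O)c1cc(Br)cc(OC)c1OCc1ccc(OC)c(OC)c1
F3 | step 4 | N-tosylhydrazone of keto ester F2 | CCOC(=O)C(=NNS(=O)(=O)c1ccc(C)cc1)c1cc(Br)cc(OC)c1OCc1ccc(OC)c(OC)c1
F4 | step 4 | ethyl 2-{5-bromo-2-[(3,4-dimethoxyphenyl)methoxy]-3-methoxyphenyl}-2-diazoacetate | CCOC(=O)C(=[N+]=[N-])c1cc(Br)cc(OC)c1OCc1ccc(OC)c(OC)c1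
F5 | step 4 | ethyl (2R,3S)-5-bromo-2-(3,4-dimethoxyphenyl)-7-methoxy-2,3-dihydro-1-benzofuran-3-carboxylate (cis) | COc1ccc([C@@H]2Oc3c(OC)cc(Br)cc3[C@@H]2C(=O)OCC)cc1OC
F0 | step 6 | none | none
F0 | step 3 | none | none
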